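## Analysis of the target

The target 17 is an open-chain tridepside. Three benzene rings (A, B, C) are joined head to tail by two aryl ester bonds: the carbonyl of ring A to O4 of ring B, and the carbonyl of ring B to O4 of ring C, which ends in a free carboxylic acid. There is no stereocentre, so every problem is one of regiochemistry and chemoselectivity. Each ring is numbered here from the carbon that bears its carbonyl (C1). All three rings then carry a hydroxyl at C2 and a methyl at C6; rings B and C are orsellinate units, and ring A has in addition a free hydroxyl at C4 and an acetate at C5. The sensitive points are the two depside esters and the aryl acetate (cleaved or scrambled by base and nucleophiles), the catechol monoacetate of ring A (acetyl shift between O5 and O4), and the electron-rich salicylic acid of ring C (decarboxylation). The synthesis is hard because five phenolic oxygens must be told apart with only O5 of ring A acetylated, and because classical depside couplings need 2,6-disubstituted benzoic acids with a protected C2 oxygen, which esterify poorly. The strategy rests on the shared C1 carbonyl / C2 hydroxyl / C6 methyl pattern: with the three C2 hydroxyls removed, every carbonyl has exactly one ortho C–H, at C2, because C6 is blocked by the methyl group.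

## Retrosynthetic reasoning

**17 to 16.** The last bond cut is the O–CH2 bond of a benzyl ether on O4 of ring A. O4 must stay covered from the point where the ring A catechol is differentiated until the oxidation is over; otherwise it would compete as a nucleophile in the esterifications and leave an oxidisable catechol monoester. The cover must come off without base, acid or nucleophile, because 17 has an acetate beside the freed phenol and two depside bonds. Neutral hydrogenolysis meets this and is the only step after the key step.

**16 to 14.** The three C2–O bonds are cut together. Each lies ortho to a carbonyl oxygen that can hold a metal, and in 14 each is the only ortho C–H of its ring. This turns rings B and C into one simple para-hydroxy-ortho-methylbenzoate unit, leaves every acid in the assembly with a single ortho substituent, and removes all C2 protecting groups. The forward reaction must oxidise three C–H bonds in one operation, pass through the tris(trifluoroacetate) 15, and leave the acetate, the depside bonds and the acid intact.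

**14 to 12 and 10, through 13.** The ester C–O bond between the ring B carbonyl and O4 of ring C is cut. The acid terminus of ring C is blocked as a tert-butyl ester in 13. This ester falls to acid at room temperature and so is orthogonal to the benzyl ether, the acetate and the aryl esters, none of which tolerate the base or hydrogenolysis that other esters would need.

**12 to 8 and 10, through 11.** The same cut one ring earlier releases the ring A acid 8 and a second molecule of 10. One building block therefore serves for both rings B and C, and the chain grows by repeating two operations.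

**10 to 9.** The tert-butyl ester is traced to the free hydroxy acid 9, which has the ring B/C substitution in place.

**8 to 5, through 6.** The acetate on O5 is put on last within ring A, after the alkyl ester of 5 has been hydrolysed to 6, because an aryl acetate would not survive that hydrolysis. From 8 onward no basic step follows.

**5 to 4.** The O4–benzyl bond is cut. In catechol 4 the two hydroxyls differ: O4 is para to the ester carbonyl and more acidic, and O3 of the benzoate (the future O5 of ring A) is flanked by the methyl group. Mono-alkylation should therefore go to O4.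

**4 to 1, through 2.** The C4–O bond is traced to a formyl group (Dakin oxidation via formate 3), and the formyl group to a C–H bond ortho to the phenol of 1. Compound 1 already holds the methyl between ester and phenol, which is the hardest substituent to introduce later. Its phenol has one free ortho position, so the C4 oxygen enters without a regiochemical choice.

## Alternatives that were turned down

**Alternative 1:** Ring A is cut across C1–C2 and C5–C6. The furan A1 supplies C2 to C5 with the silyl ether on C2 and the benzyl ether on C4. The but-2-ynoate A2 of the protected ring B–C phenol supplies C1, C6, the methyl and the depside carbonyl. Cycloaddition and opening of the oxygen bridge toward C5 should give the phenol A3.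
- For: the mechanism tells all three ring A oxygens apart, leaving only O5 free for acetylation. On this point it is stronger than the chosen route, which relies on an acidity difference in catechol 4. The orientation follows from the nucleophilic furan terminus meeting the β-carbon of the ynoate, and the reaction type is known.
- Against: A2 is a β-methyl ynoate with one activating group, a slow dienophile toward a furan whose cycloadditions are reversible. A1 is acid- and moisture-sensitive and takes several steps to make. The bridge can also open the other way. A2 still needs both orsellinate rings with benzyl-protected C2 oxygens, hence couplings of 2,6-disubstituted acids. After A3 three more operations remain (acetylation, desilylation, hydrogenolysis).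
- Comparison: the chosen route gives up the precedent of the key reaction. In return it uses one bought ring twice, makes all ester bonds from mono-ortho-substituted acids, and needs one deprotection after the key step.

**Alternative 2:** Ring B is cut across C2–C3 and C1–C6. The pyrone A4 (an enol ester of the protected ring A acid) would add the 3-methoxypropiolate A5 of the ring C phenol across its C3 and C6. Decarboxylative aromatisation would give A6, in which the new ring B joins rings A and C and carries its C2 oxygen as a methyl ether.
- For: it is the most convergent plan, since ring B is made while the outer rings are connected. The polarities match (nucleophilic pyrone C3, methoxy-bearing alkyne carbon), and the pyrone core is a cheap commodity.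
- Against: A4 is a vinylogous mixed anhydride that transfers or shifts its acyl group on heating. The push–pull alkyne of A5 is a poor dienophile, so the temperatures needed are ones that neither A4 nor the aryl alkynoate should tolerate. In A6 the C2 oxygen of ring B is a methyl ether, and cleaving it with a boron halide beside two depside esters, an acetate and four benzyl groups is a further unsolved problem. Both outer rings must carry their full oxygenation in protected, hindered form.
- Comparison: it is more convergent than the chosen route, but it exposes two labile esters to forcing conditions. The chosen route forms every ester at room temperature and puts all its risk in one step.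

**Alternative 3:** The A–B ester C–O bond and the C1–C6 bond of ring A are made in one operation. Heating dioxinone A7 with phenol A8 should acylate the phenol and give the open-chain ester A9. Aldol closure of C1 onto the C6 ketone and aromatisation would give A10, which needs only hydrogenolysis.
- For: it is biomimetic and has the shortest endgame. The hindered A–B ester is formed without coupling a 2,6-disubstituted acid, and the acetate is already in place. On these points it equals the chosen strategy.
- Against: A9 has four carbonyls and an acetoxy group between two ketones. Acetyl shifts and retro-Claisen cleavage at that carbon are likely. The aryl ester is a good leaving group, so Claisen or lactone closure with loss of A8 competes with the wanted aldol, as does the aldol of the terminal methyl onto C2. Nothing in A9 enforces one folding. A7 is a long synthesis of a fragile compound, and A8 again needs protected orsellinates.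
- Comparison: the chosen route takes its selectivity from the substitution pattern of 14 (one ortho hydrogen per carbonyl) rather than from an uncontrolled folding.

Key step: step 11

Assumption: the temporary ester on the growing acid terminus is taken as tert-butyl, and ring A is drawn from 1, which already holds the C6 methyl; monomer names use benzoate locants, so C4, C5 and C6 of ring A appear there as positions 4, 3 and 2.

## Route

Step 1
Reactants: 1 methyl 3-hydroxy-2-methylbenzoate
Product: 2 methyl 4-formyl-3-hydroxy-2-methylbenzoate
Conditions: MgCl2, Et3N, (CH2O)n, MeCN, reflux; then 1 M HCl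
Reagents that add atoms: paraformaldehyde (as formaldehyde), C=O
Why: Magnesium-mediated ortho-formylation of a phenol (Casnati–Skattebøl): the magnesium phenoxide delivers formaldehyde through a chelate to the only free ortho carbon, and the benzylic alkoxide is oxidised to the aldehyde by hydride transfer to a second formaldehyde. The para position is not reached by the chelate, and the other ortho position holds the methyl group.

Step 2
Reactants: 2 methyl 4-formyl-3-hydroxy-2-methylbenzoate
Product: 4 methyl 3,4-dihydroxy-2-methylbenzoate, via methyl 4-(formyloxy)-3-hydroxy-2-methylbenzoate 3 (not isolated)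
Conditions: 30% H2O2, NaOH, THF–H2O, 0 °C; then 1 M HCl
Reagents that add atoms: hydrogen peroxide, OO
Why: Dakin oxidation: hydroperoxide adds to the aldehyde, the aryl group (made electron-rich by the ortho phenoxide) migrates to oxygen to give formate 3, and hydroxide cleaves the formate in the flask. The methyl ester, flanked by the methyl group and deactivated by the para phenoxide, should not be hydrolysed at 0 °C.

Step 3
Reactants: 4 methyl 3,4-dihydroxy-2-methylbenzoate
Product: 5 methyl 4-(benzyloxy)-3-hydroxy-2-methylbenzoate
Conditions: BnBr (1.05 equiv), K2CO3 (1.1 equiv), DMF, 0 °C to rt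
Reagents that add atoms: benzyl bromide, BrCc1ccccc1
Why: Williamson ether synthesis on the mono-phenoxide. With one equivalent of a weak base the more acidic O4–H (para to the ester carbonyl) is ionised, and O3 is shielded by the neighbouring methyl group, so alkylation should take place at O4.

Step 4
Reactants: 5 methyl 4-(benzyloxy)-3-hydroxy-2-methylbenzoate
Product: 6 4-(benzyloxy)-3-hydroxy-2-methylbenzoic acid
Conditions: NaOH, MeOH–H2O, 60 °C; then 1 M HCl
Reagents that add atoms: sodium hydroxide, [Na+].[OH-]
Why: Saponification of a methyl ester by acyl–oxygen cleavage. The benzyl ether and the phenol are stable to aqueous base, and no base-labile group is yet present.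

Step 5
Reactants: 6 4-(benzyloxy)-3-hydroxy-2-methylbenzoic acid
Product: 8 3-acetoxy-4-(benzyloxy)-2-methylbenzoic acid, via acetic 3-acetoxy-4-(benzyloxy)-2-methylbenzoic anhydride 7 (not isolated)
Conditions: Ac2O (3 equiv), pyridine, DMAP (cat.), CH2Cl2, rt; then H2O–THF, rt
Reagents that add atoms: acetic anhydride, CC(=O)OC(C)=O
Why: DMAP-catalysed O-acetylation of the hindered phenol. The carboxyl group is acetylated as well to the mixed anhydride 7, which water and pyridine hydrolyse during work-up much faster than the aryl acetate.

Step 6
Reactants: 9 4-hydroxy-2-methylbenzoic acid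
Product: 10 tert-butyl 4-hydroxy-2-methylbenzoate
Conditions: Me2NCH(OtBu)2 (4 equiv), toluene, 80 °C
Reagents that add atoms: N,N-dimethylformamide di-tert-butyl acetal, CN(C)C(OC(C)(C)C)OC(C)(C)C
Why: Carboxyl-selective tert-butylation with a formamide acetal: the acid protonates the acetal and the carboxylate is alkylated by the tert-butyl group of the resulting alkoxyiminium ion. The less acidic phenol does not start this sequence and should stay free.

Step 7
Reactants: 8 3-acetoxy-4-(benzyloxy)-2-methylbenzoic acid; 10 tert-butyl 4-hydroxy-2-methylbenzoate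
Product: 11 tert-butyl 4-{[3-acetoxy-4-(benzyloxy)-2-methylbenzoyl]oxy}-2-methylbenzoate
Conditions: EDC·HCl, DMAP (cat.), CH2Cl2, 0 °C to rt
Reagents that add atoms: none
Why: Steglich esterification: the carbodiimide activates the acid and DMAP passes the acyl group to the phenol. The acid has only one ortho substituent, so the coupling should be fast, and the aryl acetate, buried between the methyl and benzyloxy groups, should not donate its acyl group.

Step 8
Reactants: 11 tert-butyl 4-{[3-acetoxy-4-(benzyloxy)-2-methylbenzoyl]oxy}-2-methylbenzoate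
Product: 12 4-{[3-acetoxy-4-(benzyloxy)-2-methylbenzoyl]oxy}-2-methylbenzoic acid
Conditions: TFA–CH2Cl2 (1:4), rt
Reagents that add atoms: none
Why: Acidolysis of a tert-butyl ester by alkyl–oxygen cleavage through the tert-butyl cation, lost as 2-methylpropene. Aryl esters, the aryl acetate and the aryl benzyl ether have no such cation to lose at room temperature.

Step 9
Reactants: 12 4-{[3-acetoxy-4-(benzyloxy)-2-methylbenzoyl]oxy}-2-methylbenzoic acid; 10 tert-butyl 4-hydroxy-2-methylbenzoate
Product: 13 tert-butyl 4-[(4-{[3-acetoxy-4-(benzyloxy)-2-methylbenzoyl]oxy}-2-methylbenzoyl)oxy]-2-methylbenzoate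
Conditions: EDC·HCl, DMAP (cat.), CH2Cl2, 0 °C to rt
Reagents that add atoms: none
Why: Second Steglich esterification, again with a mono-ortho-substituted acid and an unhindered phenol. Low temperature and a catalytic amount of DMAP are chosen to keep the depside bond already present from exchanging.

Step 10
Reactants: 13 tert-butyl 4-[(4-{[3-acetoxy-4-(benzyloxy)-2-methylbenzoyl]oxy}-2-methylbenzoyl)oxy]-2-methylbenzoate
Product: 14 4-[(4-{[3-acetoxy-4-(benzyloxy)-2-methylbenzoyl]oxy}-2-methylbenzoyl)oxy]-2-methylbenzoic acid
Conditions: TFA–CH2Cl2 (1:4), rt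
Reagents that add atoms: none
Why: Acidolysis of the tert-butyl ester as in step 8, giving the tris-2-deoxy tridepside acid with all other groups untouched.

Step 11
Reactants: 14 4-[(4-{[3-acetoxy-4-(benzyloxy)-2-methylbenzoyl]oxy}-2-methylbenzoyl)oxy]-2-methylbenzoic acid
Product: 16 4-[(4-{[3-acetoxy-4-(benzyloxy)-6-hydroxy-2-methylbenzoyl]oxy}-2-hydroxy-6-methylbenzoyl)oxy]-2-hydroxy-6-methylbenzoic acid, via tris-O-trifluoroacetyl benzyl ether 15 (not isolated)
Conditions: [RuCl2(p-cymene)]2 (10 mol%), PhI(OCOCF3)2 (4.5 equiv), TFA–TFAA (3:1), 80 °C; then H2O–THF, rt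
Reagents that add atoms: bis(trifluoroacetoxy)iodobenzene, FC(F)(F)C(=O)OI(OC(=O)C(F)(F)F)c1ccccc1
Why: Proposed new method: the carbonyl oxygen of each ester and of the acid binds divalent ruthenium, and trifluoroacetate-assisted concerted metalation–deprotonation at the single ortho C–H (C2 of each ring) gives a five-membered ruthenacycle. PhI(OCOCF3)2 oxidises it to a tetravalent ruthenium trifluoroacetate, C–O reductive elimination releases the aryl trifluoroacetate and divalent ruthenium, and three such cycles give 15, which the aqueous work-up hydrolyses to 16. The closest known reaction type is the ruthenium-catalysed, ester-directed ortho C–H hydroxylation of simple alkyl benzoates in the same acid–anhydride medium; an aryl ester carbonyl as director and three metalations in one molecule have not been shown. No ring is closed and no stereocentre is formed. Site selectivity is needed on all three rings and comes from the substitution pattern: every carbonyl has exactly one ortho hydrogen, the acetate of ring A has none beside it, and metalation of an O-aryl ring would need a six-membered ruthenacycle, which should be slower than the five-membered one. Each new phenol stays an electron-poor trifluoroacetate until work-up, which should protect it from further oxidation and protect ring C from protodecarboxylation.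

Step 12
Reactants: 16 4-[(4-{[3-acetoxy-4-(benzyloxy)-6-hydroxy-2-methylbenzoyl]oxy}-2-hydroxy-6-methylbenzoyl)oxy]-2-hydroxy-6-methylbenzoic acid
Product: 17 4-[(4-{[3-acetoxy-4,6-dihydroxy-2-methylbenzoyl]oxy}-2-hydroxy-6-methylbenzoyl)oxy]-2-hydroxy-6-methylbenzoic acid (target, CNP0154030.0)
Conditions: H2 (1 atm), 10% Pd/C, EtOAc, rt
Reagents that add atoms: none
Why: Hydrogenolysis of the benzylic C–O bond on palladium. Aryl esters, the acetate, the phenols and the acid are inert, and the neutral aprotic medium offers no base to move the acetyl group from O5 to the freed O4.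

## Compound list

1 | methyl 3-hydroxy-2-methylbenzoate | COC(=O)c1cccc(O)c1C | starting material
2 | methyl 4-formyl-3-hydroxy-2-methylbenzoate | COC(=O)c1ccc(C=O)c(O)c1C | intermediate
3 | methyl 4-(formyloxy)-3-hydroxy-2-methylbenzoate | COC(=O)c1ccc(OC=O)c(O)c1C | intermediate (not isolated)
4 | methyl 3,4-dihydroxy-2-methylbenzoate | COC(=O)c1ccc(O)c(O)c1C | intermediate
5 | methyl 4-(benzyloxy)-3-hydroxy-2-methylbenzoate | COC(=O)c1ccc(OCc2ccccc2)c(O)c1C | intermediate
6 | 4-(benzyloxy)-3-hydroxy-2-methylbenzoic acid | OC(=O)c1ccc(OCc2ccccc2)c(O)c1C | intermediate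
7 | acetic 3-acetoxy-4-(benzyloxy)-2-methylbenzoic anhydride | CC(=O)OC(=O)c1ccc(OCc2ccccc2)c(OC(C)=O)c1C | intermediate (not isolated)
8 | 3-acetoxy-4-(benzyloxy)-2-methylbenzoic acid (ring A acid) | CC(=O)Oc1c(OCc2ccccc2)ccc(C(=O)O)c1C | intermediate
9 | 4-hydroxy-2-methylbenzoic acid | Cc1cc(O)ccc1C(=O)O | starting material
10 | tert-butyl 4-hydroxy-2-methylbenzoate | Cc1cc(O)ccc1C(=O)OC(C)(C)C | intermediate
11 | tert-butyl 4-{[3-acetoxy-4-(benzyloxy)-2-methylbenzoyl]oxy}-2-methylbenzoate | CC(=O)Oc1c(OCc2ccccc2)ccc(C(=O)Oc2ccc(C(=O)OC(C)(C)C)c(C)c2)c1C | intermediate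
12 | 4-{[3-acetoxy-4-(benzyloxy)-2-methylbenzoyl]oxy}-2-methylbenzoic acid | CC(=O)Oc1c(OCc2ccccc2)ccc(C(=O)Oc2ccc(C(=O)O)c(C)c2)c1C | intermediate
13 | tert-butyl 4-[(4-{[3-acetoxy-4-(benzyloxy)-2-methylbenzoyl]oxy}-2-methylbenzoyl)oxy]-2-methylbenzoate | CC(=O)Oc1c(OCc2ccccc2)ccc(C(=O)Oc2ccc(C(=O)Oc3ccc(C(=O)OC(C)(C)C)c(C)c3)c(C)c2)c1C | intermediate
14 | 4-[(4-{[3-acetoxy-4-(benzyloxy)-2-methylbenzoyl]oxy}-2-methylbenzoyl)oxy]-2-methylbenzoic acid (precursor of the key step) | CC(=O)Oc1c(OCc2ccccc2)ccc(C(=O)Oc2ccc(C(=O)Oc3ccc(C(=O)O)c(C)c3)c(C)c2)c1C | intermediate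
15 | 4-[(4-{[3-acetoxy-4-(benzyloxy)-2-methyl-6-(trifluoroacetoxy)benzoyl]oxy}-2-methyl-6-(trifluoroacetoxy)benzoyl)oxy]-2-methyl-6-(trifluoroacetoxy)benzoic acid | CC(=O)Oc1c(OCc2ccccc2)cc(OC(=O)C(F)(F)F)c(C(=O)Oc2cc(C)c(C(=O)Oc3cc(C)c(C(=O)O)c(OC(=O)C(F)(F)F)c3)c(OC(=O)C(F)(F)F)c2)c1C | intermediate (not isolated)
16 | 4-[(4-{[3-acetoxy-4-(benzyloxy)-6-hydroxy-2-methylbenzoyl]oxy}-2-hydroxy-6-methylbenzoyl)oxy]-2-hydroxy-6-methylbenzoic acid (product of the key step) | CC(=O)Oc1c(OCc2ccccc2)cc(O)c(C(=O)Oc2cc(C)c(C(=O)Oc3cc(C)c(C(=O)O)c(O)c3)c(O)c2)c1C | intermediate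
17 | 4-[(4-{[3-acetoxy-4,6-dihydroxy-2-methylbenzoyl]oxy}-2-hydroxy-6-methylbenzoyl)oxy]-2-hydroxy-6-methylbenzoic acid | CC(=O)Oc1c(O)cc(O)c(C(=O)Oc2cc(C)c(C(=O)Oc3cc(C)c(C(=O)O)c(O)c3)c(O)c2)c1C | target

## Step count and least certain steps

Total step count: 12. Longest linear sequence: 11 steps (steps 1–5 and 7–12, from 1 to 17); step 6 is the only side branch.

**Step 11 (key step, proposed new method).**
- Incomplete or uneven metalation is the main risk: aryl ester carbonyls and a carboxyl group in an anhydride medium are weak donors, so mixtures of partly oxygenated products may result.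
- Metalation through a six-membered chelate could oxidise C3 or C5 of rings B and C.
- The hot acid–anhydride medium may exchange the acetate or the depside acyl groups, and may activate the free carboxyl group toward unwanted acyl transfer.
- The trivalent iodine reagent may attack the electron-rich C3 of ring A directly.
- Acidolysis of the benzyl ether is possible but harmless, since the freed O4 would be masked as a trifluoroacetate and the material would converge on 17 after step 12.
- Fallback (known chemistry): the late oxidation is given up and every C2 oxygen is brought in before the rings are joined. The fallback sets out from 8, which is oxidised at its one ortho C–H by the known carboxylate-directed hydroxylation of benzoic acids (Pd(OAc)2, KOAc, benzoquinone, O2, DMA, 115 °C) to 3-acetoxy-4-(benzyloxy)-6-hydroxy-2-methylbenzoic acid F1. Rings B and C come from commercial 2,4-dihydroxy-6-methylbenzoic acid F2, converted to tert-butyl 2,4-dihydroxy-6-methylbenzoate F3 (tert-butyl 2,2,2-trichloroacetimidate, CH2Cl2, rt). Carbodiimide coupling of F1 with F3 (DCC, cat. DMAP, CH2Cl2) acylates the free O4 of F3, whose O2 is held in a hydrogen bond to the ester carbonyl, and gives tert-butyl 4-{[3-acetoxy-4-(benzyloxy)-6-hydroxy-2-methylbenzoyl]oxy}-2-hydroxy-6-methylbenzoate F4. Acidolysis (TFA–CH2Cl2, rt) gives 4-{[3-acetoxy-4-(benzyloxy)-6-hydroxy-2-methylbenzoyl]oxy}-2-hydroxy-6-methylbenzoic acid F5. A second coupling with F3 gives tert-butyl 4-[(4-{[3-acetoxy-4-(benzyloxy)-6-hydroxy-2-methylbenzoyl]oxy}-2-hydroxy-6-methylbenzoyl)oxy]-2-hydroxy-6-methylbenzoate F6, and a second acidolysis returns to the route at 16. The price is two esterifications of 2,6-disubstituted salicylic acids, which the main route avoids.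

**Step 3 (selective benzylation).**
- Poor discrimination between the two catechol oxygens, or double alkylation, is the risk; the acidity difference is real but modest, and the second phenoxide forms as soon as base is in excess.
- Fallback: the regiochemistry is fixed by the order in which the oxygens appear, not by their acidity. It sets out from 2, whose hydroxyl is capped (MOMCl, iPr2NEt, CH2Cl2) to give methyl 4-formyl-3-(methoxymethoxy)-2-methylbenzoate F7. Baeyer–Villiger oxidation (mCPBA, CH2Cl2) gives methyl 4-(formyloxy)-3-(methoxymethoxy)-2-methylbenzoate F8, and methanolysis (K2CO3, MeOH) gives methyl 4-hydroxy-3-(methoxymethoxy)-2-methylbenzoate F9 with a single free phenol. Benzylation (BnBr, K2CO3, DMF) gives methyl 4-(benzyloxy)-3-(methoxymethoxy)-2-methylbenzoate F10, and acidic methanolysis of the acetal (HCl, MeOH) returns to the route at 5. This replaces steps 2 and 3.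

**Step 6 (tert-butyl ester of a hydroxy acid).**
- Competing tert-butylation of the phenol or incomplete conversion is the risk, since the alkylating ion is not fully selective for carboxylate.
- Fallback: a different temporary ester made by carboxylate alkylation and removed by allyl transfer. It sets out from 9, which with allyl bromide and KHCO3 in DMF gives allyl 4-hydroxy-2-methylbenzoate F11 (bicarbonate ionises only the acid). Steglich coupling with 8 gives allyl 4-{[3-acetoxy-4-(benzyloxy)-2-methylbenzoyl]oxy}-2-methylbenzoate F12, and Pd(PPh3)4 (zerovalent palladium) with PhSiH3 in CH2Cl2 returns to the route at 12. Coupling of 12 with F11 gives allyl 4-[(4-{[3-acetoxy-4-(benzyloxy)-2-methylbenzoyl]oxy}-2-methylbenzoyl)oxy]-2-methylbenzoate F13, and the same deallylation returns to the route at 14.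

**Step 9 (second esterification; step 7 shares the risk in milder form).**
- DMAP-catalysed acyl transfer may scramble the depside bond already present in 12 or the acetate, and the O-acylisourea may rearrange to an N-acylurea if the ortho methyl slows the esterification.
- Fallback: a convergent order in which the ring A acid meets a coupling only once. It sets out from 9 and 10. Double benzylation of 9 (BnBr, K2CO3, DMF) gives benzyl 4-(benzyloxy)-2-methylbenzoate F14, and saponification (NaOH, MeOH–H2O) gives 4-(benzyloxy)-2-methylbenzoic acid F15. Steglich coupling with 10 gives tert-butyl 4-{[4-(benzyloxy)-2-methylbenzoyl]oxy}-2-methylbenzoate F16, and hydrogenolysis (H2, 10% Pd/C, EtOAc) gives tert-butyl 4-[(4-hydroxy-2-methylbenzoyl)oxy]-2-methylbenzoate F17. Coupling of F17 with 8 returns to the route at 13.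

## Further compounds

F1 | step 11 | 3-acetoxy-4-(benzyloxy)-6-hydroxy-2-methylbenzoic acid | CC(=O)Oc1c(OCc2ccccc2)cc(O)c(C(=O)O)c1C
F2 | step 11 | 2,4-dihydroxy-6-methylbenzoic acid (orsellinic acid) | Cc1cc(O)cc(O)c1C(=O)O
F3 | step 11 | tert-butyl 2,4-dihydroxy-6-methylbenzoate | Cc1cc(O)cc(O)c1C(=O)OC(C)(C)C
F4 | step 11 | tert-butyl 4-{[3-acetoxy-4-(benzyloxy)-6-hydroxy-2-methylbenzoyl]oxy}-2-hydroxy-6-methylbenzoate | CC(=O)Oc1c(OCc2ccccc2)cc(O)c(C(=O)Oc2cc(C)c(C(=O)OC(C)(C)C)c(O)c2)c1C
F5 | step 11 | 4-{[3-acetoxy-4-(benzyloxy)-6-hydroxy-2-methylbenzoyl]oxy}-2-hydroxy-6-methylbenzoic acid | CC(=O)Oc1c(OCc2ccccc2)cc(O)c(C(=O)Oc2cc(C)c(C(=O)O)c(O)c2)c1C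
F6 | step 11 | tert-butyl 4-[(4-{[3-acetoxy-4-(benzyloxy)-6-hydroxy-2-methylbenzoyl]oxy}-2-hydroxy-6-methylbenzoyl)oxy]-2-hydroxy-6-methylbenzoate | CC(=O)Oc1c(OCc2ccccc2)cc(O)c(C(=O)Oc2cc(C)c(C(=O)Oc3cc(C)c(C(=O)OC(C)(C)C)c(O)c3)c(O)c2)c1C
F7 | step 3 | methyl 4-formyl-3-(methoxymethoxy)-2-methylbenzoate | COCOc1c(C=O)ccc(C(=O)OC)c1C
F8 | step 3 | methyl 4-(formyloxy)-3-(methoxymethoxy)-2-methylbenzoate | COCOc1c(OC=O)ccc(C(=O)OC)c1C
F9 | step 3 | methyl 4-hydroxy-3-(methoxymethoxy)-2-methylbenzoate | COCOc1c(O)ccc(C(=O)OC)c1C
F10 | step 3 | methyl 4-(benzyloxy)-3-(methoxymethoxy)-2-methylbenzoate | COCOc1c(OCc2ccccc2)ccc(C(=O)OC)c1C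
F11 | step 6 | allyl 4-hydroxy-2-methylbenzoate | C=CCOC(=O)c1ccc(O)cc1C
F12 | step 6 | allyl 4-{[3-acetoxy-4-(benzyloxy)-2-methylbenzoyl]oxy}-2-methylbenzoate | CC(=O)Oc1c(OCc2ccccc2)ccc(C(=O)Oc2ccc(C(=O)OCC=C)c(C)c2)c1C
F13 | step 6 | allyl 4-[(4-{[3-acetoxy-4-(benzyloxy)-2-methylbenzoyl]oxy}-2-methylbenzoyl)oxy]-2-methylbenzoate | CC(=O)Oc1c(OCc2ccccc2)ccc(C(=O)Oc2ccc(C(=O)Oc3ccc(C(=O)OCC=C)c(C)c3)c(C)c2)c1C
F14 | step 9 | benzyl 4-(benzyloxy)-2-methylbenzoate | Cc1cc(OCc2ccccc2)ccc1C(=O)OCc1ccccc1
F15 | step 9 | 4-(benzyloxy)-2-methylbenzoic acid | Cc1cc(OCc2ccccc2)ccc1C(=O)O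
F16 | step 9 | tert-butyl 4-{[4-(benzyloxy)-2-methylbenzoyl]oxy}-2-methylbenzoate | Cc1cc(OCc2ccccc2)ccc1C(=O)Oc1ccc(C(=O)OC(C)(C)C)c(C)c1
F17 | step 9 | tert-butyl 4-[(4-hydroxy-2-methylbenzoyl)oxy]-2-methylbenzoate | Cc1cc(O)ccc1C(=O)Oc1ccc(C(=O)OC(C)(C)C)c(C)c1
A1 | alternative 1 | 4-(benzyloxy)-2-[(tert-butyldimethylsilyl)oxy]furan | CC(C)(C)[Si](C)(C)Oc1cc(OCc2ccccc2)co1
A2 | alternative 1 | benzyl 2-(benzyloxy)-4-{[2-(benzyloxy)-4-(but-2-ynoyloxy)-6-methylbenzoyl]oxy}-6-methylbenzoate | CC#CC(=O)Oc1cc(C)c(C(=O)Oc2cc(C)c(C(=O)OCc3ccccc3)c(OCc3ccccc3)c2)c(OCc2ccccc2)c1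
A3 | alternative 1 | benzyl 2-(benzyloxy)-4-{[2-(benzyloxy)-4-({4-(benzyloxy)-2-[(tert-butyldimethylsilyl)oxy]-5-hydroxy-6-methylbenzoyl}oxy)-6-methylbenzoyl]oxy}-6-methylbenzoate | Cc1c(O)c(OCc2ccccc2)cc(O[Si](C)(C)C(C)(C)C)c1C(=O)Oc1cc(C)c(C(=O)Oc2cc(C)c(C(=O)OCc3ccccc3)c(OCc3ccccc3)c2)c(OCc2ccccc2)c1
A4 | alternative 2 | 6-methyl-2-oxo-2H-pyran-4-yl 3-acetoxy-4,6-bis(benzyloxy)-2-methylbenzoate | CC(=O)Oc1c(OCc2ccccc2)cc(OCc2ccccc2)c(C(=O)Oc2cc(C)oc(=O)c2)c1C
A5 | alternative 2 | benzyl 2-(benzyloxy)-4-[(3-methoxyprop-2-ynoyl)oxy]-6-methylbenzoate | COC#CC(=O)Oc1cc(C)c(C(=O)OCc2ccccc2)c(OCc2ccccc2)c1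
A6 | alternative 2 | benzyl 4-[(4-{[3-acetoxy-4,6-bis(benzyloxy)-2-methylbenzoyl]oxy}-2-methoxy-6-methylbenzoyl)oxy]-2-(benzyloxy)-6-methylbenzoate | CC(=O)Oc1c(OCc2ccccc2)cc(OCc2ccccc2)c(C(=O)Oc2cc(C)c(C(=O)Oc3cc(C)c(C(=O)OCc4ccccc4)c(OCc4ccccc4)c3)c(OC)c2)c1C
A7 | alternative 3 | 6-(3-acetoxy-2,4-dioxopentyl)-2,2-dimethyl-4H-1,3-dioxin-4-one (racemic) | CC(=O)C(OC(C)=O)C(=O)CC1=CC(=O)OC(C)(C)O1
A8 | alternative 3 | benzyl 2-(benzyloxy)-4-{[2-(benzyloxy)-4-hydroxy-6-methylbenzoyl]oxy}-6-methylbenzoate | Oc1cc(C)c(C(=O)Oc2cc(C)c(C(=O)OCc3ccccc3)c(OCc3ccccc3)c2)c(OCc2ccccc2)c1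
A9 | alternative 3 | benzyl 4-({4-[(6-acetoxy-3,5,7-trioxooctanoyl)oxy]-2-(benzyloxy)-6-methylbenzoyl}oxy)-2-(benzyloxy)-6-methylbenzoate (racemic) | CC(=O)C(OC(C)=O)C(=O)CC(=O)CC(=O)Oc1cc(C)c(C(=O)Oc2cc(C)c(C(=O)OCc3ccccc3)c(OCc3ccccc3)c2)c(OCc2ccccc2)c1
A10 | alternative 3 | benzyl 4-[(4-{[3-acetoxy-4,6-dihydroxy-2-methylbenzoyl]oxy}-2-(benzyloxy)-6-methylbenzoyl)oxy]-2-(benzyloxy)-6-methylbenzoate | CC(=O)Oc1c(O)cc(O)c(C(=O)Oc2cc(C)c(C(=O)Oc3cc(C)c(C(=O)OCc4ccccc4)c(OCc4ccccc4)c3)c(OCc4ccccc4)c2)c1C
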